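## Retrosynthetic overview

1. Target 22 ⇐ ring-closing metathesis at C4=C5 of seco diene 21; the ten-membered carbocycle closes last and its oxygen bridge enforces the Z alkene.
2. 21 ⇐ indium allylation of acrolein with allyl bromide 17 (C6–C7 bond, cis α-methylene lactone), then acid (10,14-diol released, five-membered hemiketal closes).
3. 17 ⇐ Baylis–Hillman reaction and bromination of aldehyde 14; 14 ⇐ Weinreb ketone synthesis, esterification and oxidation from 8.
4. Key step: the C10–C1 bond is made by adding the C10 radical of hydroxy lactone 4 (hydrogen-atom abstraction) to acrylamide 5. The sacrificial C14–O8 lactone relays C8 to C10 and is then reduced to the C14 and C8 hydroxyls.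
5. Ring order: butyrolactone (chiral pool, sacrificial) → dioxolane (temporary) → α-methylene lactone → tetrahydrofuran hemiketal → ten-membered ring.

Locants (germacrane type): C1–C10 ring carbons (C3 hemiketal carbon, C4=C5, C6 lactone carbinol, C8 acyloxy carbon, C10 quaternary ether carbon), C11–C13 methylene lactone, C14 CH2OH, C15 vinyl methyl.

Assumption: (R)-5-(hydroxymethyl)oxolan-2-one, (R)-2-methylbutanoic acid and N-methoxy-N-methylprop-2-enamide are taken as commercial.

## Route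

Step 1
Reactants: 1 (5R)-5-(hydroxymethyl)oxolan-2-one
Product: 2 (5R)-5-{[(triethylsilyl)oxy]methyl}oxolan-2-one
Conditions: Et3SiCl, imidazole, CH2Cl2, 0 °C
Reagents that add atoms: chlorotriethylsilane, CC[Si](Cl)(CC)CC
Why: Silyl ether protection of the primary alcohol (the future C7) prevents translactonisation in step 2, and the CH2OSiEt3 group later shields one face of the lactone; C8 comes unchanged from 1.

Step 2
Reactants: 2 (5R)-5-{[(triethylsilyl)oxy]methyl}oxolan-2-one
Product: 4 (3RS,5R)-3-hydroxy-5-{[(triethylsilyl)oxy]methyl}oxolan-2-one, via potassium enolate 3 (not isolated)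
Conditions: KN(SiMe3)2, THF, −78 °C; 3-phenyl-2-(phenylsulfonyl)oxaziridine, −78 °C; AcOH
Reagents that add atoms: 3-phenyl-2-(phenylsulfonyl)oxaziridine, O=S(=O)(c1ccccc1)N1OC1c1ccccc1
Why: Davis α-hydroxylation of the lactone enolate installs O10; the new carbinol centre is an epimer mixture that does not matter because it becomes the radical centre in step 3.

Step 3
Reactants: 4 (3RS,5R)-3-hydroxy-5-{[(triethylsilyl)oxy]methyl}oxolan-2-one; 5 N-methoxy-N-methylprop-2-enamide
Product: 6 3-[(3R,5R)-3-hydroxy-2-oxo-5-{[(triethylsilyl)oxy]methyl}oxolan-3-yl]-N-methoxy-N-methylpropanamide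
Conditions: Ir[dF(CF3)ppy]2(dtbbpy)PF6 (1 mol%), quinuclidine (10 mol%), Bu4N(H2PO4) (25 mol%), 5 (3 equiv), MeCN, blue LEDs, 25 °C
Reagents that add atoms: none
Why: Proposed new method: the quinuclidinium radical cation formed by the photoexcited iridium catalyst abstracts the weak C10–H of the phosphate-hydrogen-bonded carbinol (captodative, flanked by OH and C=O), and the planar ring radical, the same from both epimers of 4, adds to 5 in a Giese reaction on the face opposite the C8 CH2OSiEt3 group (1,3-induction across the five-membered ring, dr of about 5:1 or better expected), which sets the quaternary C10 with C1 trans to C7 before reduction and protonation of the α-amido radical; the closest known reactions are the photoredox/quinuclidine/phosphate α-C–H alkylation of alcohols with acrylates and trans-selective Giese additions of γ-substituted butyrolactone and dioxolanone α-radicals.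

Step 4
Reactants: 6 3-[(3R,5R)-3-hydroxy-2-oxo-5-{[(triethylsilyl)oxy]methyl}oxolan-3-yl]-N-methoxy-N-methylpropanamide
Product: 7 (4R,6R)-4,6-dihydroxy-4-(hydroxymethyl)-N-methoxy-N-methyl-7-[(triethylsilyl)oxy]heptanamide
Conditions: NaBH4, EtOH, 0 °C to rt
Reagents that add atoms: none
Why: Borohydride reduction of the α-hydroxy-activated lactone unzips the template into the C14 and C8 hydroxyls while the Weinreb amide is inert to NaBH4; no stereocentre is touched.

Step 5
Reactants: 7 (4R,6R)-4,6-dihydroxy-4-(hydroxymethyl)-N-methoxy-N-methyl-7-[(triethylsilyl)oxy]heptanamide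
Product: 8 3-[(4R)-4-{(2R)-2-hydroxy-3-[(triethylsilyl)oxy]propyl}-2,2-dimethyl-1,3-dioxolan-4-yl]-N-methoxy-N-methylpropanamide
Conditions: 2-methoxypropene (1.1 equiv), PPTS (cat.), CH2Cl2, 0 °C
Reagents that add atoms: 2-methoxypropene, COC(C)=C
Why: Kinetic acetonide formation, in which the primary C14 hydroxyl adds to the enol ether and closes on the adjacent tertiary C10 hydroxyl (five-membered ring), leaves only the C8 hydroxyl free.

Step 6
Reactants: 8 3-[(4R)-4-{(2R)-2-hydroxy-3-[(triethylsilyl)oxy]propyl}-2,2-dimethyl-1,3-dioxolan-4-yl]-N-methoxy-N-methylpropanamide; 9 isopropenylmagnesium bromide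
Product: 10 5-[(4R)-4-{(2R)-2-hydroxy-3-[(triethylsilyl)oxy]propyl}-2,2-dimethyl-1,3-dioxolan-4-yl]-2-methylpent-1-en-3-one
Conditions: 9 (3 equiv), THF, −20 to 0 °C; cold aq. NH4Cl
Reagents that add atoms: none
Why: Weinreb ketone synthesis, in which the chelated tetrahedral adduct survives until work-up so that the isopropenyl ketone (C3, C4, C15) forms without over-addition; the C8 magnesium alkoxide is a spectator.

Step 7
Reactants: 10 5-[(4R)-4-{(2R)-2-hydroxy-3-[(triethylsilyl)oxy]propyl}-2,2-dimethyl-1,3-dioxolan-4-yl]-2-methylpent-1-en-3-one; 11 (2R)-2-methylbutanoic acid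
Product: 12 (2R)-1-[(4R)-2,2-dimethyl-4-(4-methyl-3-oxopent-4-en-1-yl)-1,3-dioxolan-4-yl]-3-[(triethylsilyl)oxy]propan-2-yl (2R)-2-methylbutanoate
Conditions: 11, EDC·HCl, DMAP (cat.), CH2Cl2, 0 °C to rt
Reagents that add atoms: none
Why: Steglich esterification puts the ester on the only free hydroxyl, with low temperature and catalytic DMAP limiting epimerisation of the α-branched acid.

Step 8
Reactants: 12 (2R)-1-[(4R)-2,2-dimethyl-4-(4-methyl-3-oxopent-4-en-1-yl)-1,3-dioxolan-4-yl]-3-[(triethylsilyl)oxy]propan-2-yl (2R)-2-methylbutanoate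
Product: 14 (2R)-1-[(4R)-2,2-dimethyl-4-(4-methyl-3-oxopent-4-en-1-yl)-1,3-dioxolan-4-yl]-3-oxopropan-2-yl (2R)-2-methylbutanoate, via alkoxysulfonium chloride 13 (not isolated)
Conditions: (COCl)2, DMSO, CH2Cl2, −78 to −30 °C; Et3N, to 0 °C
Reagents that add atoms: none
Why: Swern oxidation, which is known to convert primary triethylsilyl ethers directly into aldehydes, gives the C7 aldehyde without a separate desilylation and without epimerising C8 at low temperature.

Step 9
Reactants: 14 (2R)-1-[(4R)-2,2-dimethyl-4-(4-methyl-3-oxopent-4-en-1-yl)-1,3-dioxolan-4-yl]-3-oxopropan-2-yl (2R)-2-methylbutanoate; 15 methyl prop-2-enoate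
Product: 16 methyl (3RS,4R)-5-[(4R)-2,2-dimethyl-4-(4-methyl-3-oxopent-4-en-1-yl)-1,3-dioxolan-4-yl]-3-hydroxy-2-methylidene-4-{[(2R)-2-methylbutanoyl]oxy}pentanoate
Conditions: 15 (neat, excess), DABCO, rt; used at once
Reagents that add atoms: none
Why: Morita–Baylis–Hillman reaction of the electron-poor α-acyloxy aldehyde is fast, the isopropenyl ketone has no α-hydrogen and cannot enter the cycle, and the new carbinol centre is erased in step 10 (prompt use forestalls a 1,2-acyl shift).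

Step 10
Reactants: 16 methyl (3RS,4R)-5-[(4R)-2,2-dimethyl-4-(4-methyl-3-oxopent-4-en-1-yl)-1,3-dioxolan-4-yl]-3-hydroxy-2-methylidene-4-{[(2R)-2-methylbutanoyl]oxy}pentanoate
Product: 17 methyl (2Z,4R)-2-(bromomethyl)-5-[(4R)-2,2-dimethyl-4-(4-methyl-3-oxopent-4-en-1-yl)-1,3-dioxolan-4-yl]-4-{[(2R)-2-methylbutanoyl]oxy}pent-2-enoate
Conditions: NBS, Me2S, CH2Cl2, −20 °C to rt
Reagents that add atoms: N-bromosuccinimide, O=C1CCC(=O)N1Br
Why: Corey–Kim-type activation of the allylic alcohol and SN2′ delivery of bromide give the conjugated (Z)-2-(bromomethyl)enoate under neutral conditions from both carbinol epimers.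

Step 11
Reactants: 17 methyl (2Z,4R)-2-(bromomethyl)-5-[(4R)-2,2-dimethyl-4-(4-methyl-3-oxopent-4-en-1-yl)-1,3-dioxolan-4-yl]-4-{[(2R)-2-methylbutanoyl]oxy}pent-2-enoate; 18 prop-2-enal
Product: 21 (1R)-1-[(2S,3R)-2-ethenyl-4-methylidene-5-oxooxolan-3-yl]-2-[(2R,5RS)-5-hydroxy-2-(hydroxymethyl)-5-(prop-1-en-2-yl)oxolan-2-yl]ethyl (2R)-2-methylbutanoate, via homoallylic alcohol 19 (not isolated), via lactone acetonide 20 (not isolated)
Conditions: In powder, 18 (3 equiv), THF–H2O (1:1), rt; then AcOH–H2O (4:1), 40 °C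
Reagents that add atoms: none
Why: Indium Barbier allylation in water attacks through the γ-carbon in a cyclic chair with the C8 substituent cis to the CH2In arm, which gives the syn C6/C7 adduct, and the A(1,3)-minimised conformer (C8–H in plane, C9 chain anti to the incoming aldehyde, ester oxygen on the indium side) sets C7 against C8; acid then lactonises to the cis-fused α-methylene lactone, removes the acetonide and lets the C10 hydroxyl close the five-membered hemiketal on the C3 ketone (epimers at C3 equilibrate through the open hydroxy enone).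

Step 12
Reactants: 21 (1R)-1-[(2S,3R)-2-ethenyl-4-methylidene-5-oxooxolan-3-yl]-2-[(2R,5RS)-5-hydroxy-2-(hydroxymethyl)-5-(prop-1-en-2-yl)oxolan-2-yl]ethyl (2R)-2-methylbutanoate
Product: 22 CNP0328225.2 (3S,4Z,6S,7R,8R,10R; locants as above)
Conditions: second-generation Hoveyda–Grubbs catalyst RuCl2(SIMes)(=CH-C6H4-2-OiPr) (15 mol%), 1,4-benzoquinone (30 mol%), toluene (1 mM), 100 °C
Reagents that add atoms: none
Why: Ring-closing metathesis starts at the C6 vinyl group and closes onto the isopropenyl group (reached through the hemiketal/hydroxy-enone equilibrium) with loss of ethene; only the Z alkene fits the oxygen-bridged ring, and the bridged hemiketal fixes C3 under thermodynamic control.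

## Compound list

1 | (5R)-5-(hydroxymethyl)oxolan-2-one | OC[C@H]1CCC(=O)O1 | starting material
2 | (5R)-5-{[(triethylsilyl)oxy]methyl}oxolan-2-one | CC[Si](CC)(CC)OC[C@H]1CCC(=O)O1 | intermediate
3 | potassium (5R)-5-{[(triethylsilyl)oxy]methyl}-4,5-dihydrofuran-2-olate (enolate of 2) | CC[Si](CC)(CC)OC[C@H]1CC=C([O-])O1.[K+] | intermediate
4 | (3RS,5R)-3-hydroxy-5-{[(triethylsilyl)oxy]methyl}oxolan-2-one | CC[Si](CC)(CC)OC[C@H]1CC(O)C(=O)O1 | intermediate
5 | N-methoxy-N-methylprop-2-enamide | C=CC(=O)N(C)OC | starting material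
6 | 3-[(3R,5R)-3-hydroxy-2-oxo-5-{[(triethylsilyl)oxy]methyl}oxolan-3-yl]-N-methoxy-N-methylpropanamide | CC[Si](CC)(CC)OC[C@H]1C[C@](O)(CCC(=O)N(C)OC)C(=O)O1 | intermediate
7 | (4R,6R)-4,6-dihydroxy-4-(hydroxymethyl)-N-methoxy-N-methyl-7-[(triethylsilyl)oxy]heptanamide | CC[Si](CC)(CC)OC[C@H](O)C[C@@](O)(CO)CCC(=O)N(C)OC | intermediate
8 | 3-[(4R)-4-{(2R)-2-hydroxy-3-[(triethylsilyl)oxy]propyl}-2,2-dimethyl-1,3-dioxolan-4-yl]-N-methoxy-N-methylpropanamide | CC[Si](CC)(CC)OC[C@H](O)C[C@]1(CCC(=O)N(C)OC)COC(C)(C)O1 | intermediate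
9 | isopropenylmagnesium bromide | C=C(C)[Mg]Br | starting material
10 | 5-[(4R)-4-{(2R)-2-hydroxy-3-[(triethylsilyl)oxy]propyl}-2,2-dimethyl-1,3-dioxolan-4-yl]-2-methylpent-1-en-3-one | CC[Si](CC)(CC)OC[C@H](O)C[C@]1(CCC(=O)C(C)=C)COC(C)(C)O1 | intermediate
11 | (2R)-2-methylbutanoic acid | CC[C@@H](C)C(=O)O | starting material
12 | (2R)-1-[(4R)-2,2-dimethyl-4-(4-methyl-3-oxopent-4-en-1-yl)-1,3-dioxolan-4-yl]-3-[(triethylsilyl)oxy]propan-2-yl (2R)-2-methylbutanoate | CC[Si](CC)(CC)OC[C@H](OC(=O)[C@H](C)CC)C[C@]1(CCC(=O)C(C)=C)COC(C)(C)O1 | intermediate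
13 | {(2R)-3-[(4R)-2,2-dimethyl-4-(4-methyl-3-oxopent-4-en-1-yl)-1,3-dioxolan-4-yl]-2-{[(2R)-2-methylbutanoyl]oxy}propoxy}dimethylsulfonium chloride | C[S+](C)OC[C@H](OC(=O)[C@H](C)CC)C[C@]1(CCC(=O)C(C)=C)COC(C)(C)O1.[Cl-] | intermediate
14 | (2R)-1-[(4R)-2,2-dimethyl-4-(4-methyl-3-oxopent-4-en-1-yl)-1,3-dioxolan-4-yl]-3-oxopropan-2-yl (2R)-2-methylbutanoate | O=C[C@H](OC(=O)[C@H](C)CC)C[C@]1(CCC(=O)C(C)=C)COC(C)(C)O1 | intermediate
15 | methyl prop-2-enoate | C=CC(=O)OC | starting material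
16 | methyl (3RS,4R)-5-[(4R)-2,2-dimethyl-4-(4-methyl-3-oxopent-4-en-1-yl)-1,3-dioxolan-4-yl]-3-hydroxy-2-methylidene-4-{[(2R)-2-methylbutanoyl]oxy}pentanoate | C=C(C(=O)OC)C(O)[C@H](OC(=O)[C@H](C)CC)C[C@]1(CCC(=O)C(C)=C)COC(C)(C)O1 | intermediate
17 | methyl (2Z,4R)-2-(bromomethyl)-5-[(4R)-2,2-dimethyl-4-(4-methyl-3-oxopent-4-en-1-yl)-1,3-dioxolan-4-yl]-4-{[(2R)-2-methylbutanoyl]oxy}pent-2-enoate | BrC/C(C(=O)OC)=C\[C@H](OC(=O)[C@H](C)CC)C[C@]1(CCC(=O)C(C)=C)COC(C)(C)O1 | intermediate
18 | prop-2-enal | C=CC=O | starting material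
19 | methyl (3S,4R)-5-[(4R)-2,2-dimethyl-4-(4-methyl-3-oxopent-4-en-1-yl)-1,3-dioxolan-4-yl]-3-[(1S)-1-hydroxyprop-2-en-1-yl]-2-methylidene-4-{[(2R)-2-methylbutanoyl]oxy}pentanoate | C=C[C@H](O)[C@H](C(=C)C(=O)OC)[C@H](OC(=O)[C@H](C)CC)C[C@]1(CCC(=O)C(C)=C)COC(C)(C)O1 | intermediate
20 | (1R)-2-[(4R)-2,2-dimethyl-4-(4-methyl-3-oxopent-4-en-1-yl)-1,3-dioxolan-4-yl]-1-[(2S,3R)-2-ethenyl-4-methylidene-5-oxooxolan-3-yl]ethyl (2R)-2-methylbutanoate | C=C1C(=O)O[C@@H](C=C)[C@H]1[C@H](OC(=O)[C@H](C)CC)C[C@]2(CCC(=O)C(C)=C)COC(C)(C)O2 | intermediate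
21 | (1R)-1-[(2S,3R)-2-ethenyl-4-methylidene-5-oxooxolan-3-yl]-2-[(2R,5RS)-5-hydroxy-2-(hydroxymethyl)-5-(prop-1-en-2-yl)oxolan-2-yl]ethyl (2R)-2-methylbutanoate | C=C1C(=O)O[C@@H](C=C)[C@H]1[C@H](OC(=O)[C@H](C)CC)C[C@@]2(CO)CCC(O)(C(C)=C)O2 | intermediate
22 | CNP0328225.2: (3S,4Z,6S,7R,8R,10R)-3,10-epoxy-3,14-dihydroxy-8-{[(2R)-2-methylbutanoyl]oxy}germacra-4,11(13)-dien-12,6-olide (locants as above) | C=C1C(=O)O[C@H]2/C=C(/C)[C@]3(O)CC[C@](CO)(C[C@@H](OC(=O)[C@H](C)CC)[C@@H]12)O3 | target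

## Step count and risks

Total step count: 12. Longest linear sequence: 12 steps (1 → 22); compounds 5, 9, 11, 15 and 18 are bought.

The three steps most likely to fail:

Step 3. Hydrogen abstraction may compete at the CH2OSi group, or the stabilised C10 radical may add too slowly to the acrylamide. Fallback: set out from 4 and oxidise it with Dess–Martin periodinane to (5R)-5-{[(triethylsilyl)oxy]methyl}oxolane-2,3-dione F1. The same C10 radical is then made reductively as a samarium ketyl (SmI2, t-BuOH, THF, −78 °C) in the presence of 5; it adds again on the face opposite the C8 substituent and the route is rejoined at 6.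

Step 11. The allylindium may expel the C8 carboxylate by 1,4-elimination, or the C7/C8 facial control may be poor. Fallback: set out from 17; palladium-catalysed borylation (B2pin2, Pd2(dba)3, KOAc, DMSO) gives methyl (2E,4R)-5-[(4R)-2,2-dimethyl-4-(4-methyl-3-oxopent-4-en-1-yl)-1,3-dioxolan-4-yl]-4-{[(2R)-2-methylbutanoyl]oxy}-2-[(4,4,5,5-tetramethyl-1,3,2-dioxaborolan-2-yl)methyl]pent-2-enoate F2, which has no carbon–metal bond able to eliminate. Allylboration of 18 under a chiral phosphoric acid ((R)-TRIP or its enantiomer, toluene, −30 °C) goes through a closed chair, gives the same syn adduct with the C6/C7 face now set by the catalyst, and rejoins the route at 19.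

Step 12. The isopropenyl group sits on a fully substituted carbon and the ring being closed is bridged. Fallback: set out from 20, isolated when the second stage of step 11 is run with PPTS in CH2Cl2 instead of aqueous acetic acid. Metathesis of this open-chain enone closes the unbridged ten-membered ring to the (4Z,6S,7R,8R,10R)-10,14-(isopropylidenedioxy)-8-{[(2R)-2-methylbutanoyl]oxy}-3-oxogermacra-4,11(13)-dien-12,6-olide F3. Aqueous acetic acid then frees the 10,14-diol, whose C10 hydroxyl adds across the ring to the C3 ketone and gives 22.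

## Further compounds

F1 | step 3 | (5R)-5-{[(triethylsilyl)oxy]methyl}oxolane-2,3-dione | CC[Si](CC)(CC)OC[C@H]1CC(=O)C(=O)O1
F2 | step 11 | methyl (2E,4R)-5-[(4R)-2,2-dimethyl-4-(4-methyl-3-oxopent-4-en-1-yl)-1,3-dioxolan-4-yl]-4-{[(2R)-2-methylbutanoyl]oxy}-2-[(4,4,5,5-tetramethyl-1,3,2-dioxaborolan-2-yl)methyl]pent-2-enoate | CC1(C)OB(C/C(C(=O)OC)=C\[C@H](OC(=O)[C@H](C)CC)C[C@]2(CCC(=O)C(C)=C)COC(C)(C)O2)OC1(C)C
F3 | step 12 | (4Z,6S,7R,8R,10R)-10,14-(isopropylidenedioxy)-8-{[(2R)-2-methylbutanoyl]oxy}-3-oxogermacra-4,11(13)-dien-12,6-olide | C=C1C(=O)O[C@H]2/C=C(/C)C(=O)CC[C@@]3(C[C@@H](OC(=O)[C@H](C)CC)[C@@H]12)COC(C)(C)O3
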